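**Strategy.** Labdane numbering is used. Both rings are opened at once by cutting ring A at C3–C4 and at the C5–C10 ring fusion, which leads back to an acyclic tetraene: an (E)-enoyl imide (C4=C5) tied through C6–C7–C8=C9 to a terminal diene (C10=C1–C2=C3). The tetrasubstituted C8=C9 alkene of ring B is exploited as a rigid, Z-configured tether element. One Me2AlCl-promoted intramolecular Diels–Alder reaction closes rings A and B and sets C5 and the quaternary C10 (trans fusion) under control of an (R)-4-benzyloxazolidinone; the C10 methyl then directs methylation at C4, and the residual C1=C2 alkene is reduced by diimide.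

Key step: step 13

Remark: the given configuration is read as (4S,5R,10S), i.e. H-5 trans to the C10 methyl group and the carboxyl group cis to it; compounds 1, 6, 18 and 19 are taken to be catalogue materials.

**Route**

Step 1
Reactants: 1 tert-butyldimethyl(pent-4-yn-1-yloxy)silane
Product: 3 ethyl 6-[(tert-butyldimethylsilyl)oxy]hex-2-ynoate, via lithium acetylide 2 (not isolated)
Conditions: n-BuLi, THF, −78 °C; then ClCO2Et, −78 °C to 0 °C
Reagents that add atoms: ethyl chloroformate, CCOC(=O)Cl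
Why: Deprotonation of the terminal alkyne and C-acylation of the lithium acetylide with a chloroformate (acetylide acylation) should give the alkynoate, the silyl ether being inert to both reagents.

Step 2
Reactants: 3 ethyl 6-[(tert-butyldimethylsilyl)oxy]hex-2-ynoate
Product: 5 ethyl (2E)-6-[(tert-butyldimethylsilyl)oxy]-2-iodo-3-methylhex-2-enoate, via alkenylcuprate 4 (not isolated)
Conditions: Me2CuLi (from MeLi and CuI), THF, −78 °C; then I2, THF, −78 °C
Reagents that add atoms: lithium dimethylcuprate, [Li+].C[Cu-]C; iodine, [I][I]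
Why: Conjugate addition of the Gilman cuprate to the alkynoate is a syn-carbocupration that places the new methyl (C17) and copper cis on the alkene, and iodinolysis of the alkenyl–copper bond at −78 °C, before any equilibration through the allenoate, should occur with retention, so that iodine ends up cis to the methyl group and the ester (future C10) cis to the silyloxypropyl chain (C5–C7).

Step 3
Reactants: 6 (2E)-3-methylpent-2-en-4-yn-1-ol
Product: 7 tert-butyl{[(2E)-3-methylpent-2-en-4-yn-1-yl]oxy}diphenylsilane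
Conditions: t-BuPh2SiCl, imidazole, DMF, 0 °C to rt
Reagents that add atoms: tert-butyl(chloro)diphenylsilane, CC(C)(C)[Si](Cl)(c1ccccc1)c1ccccc1
Why: Standard silylation of a primary allylic alcohol; the bulky diphenylsilyl ether is chosen to outlast the later selective removal of the dimethylsilyl ether.

Step 4
Reactants: 7 tert-butyl{[(2E)-3-methylpent-2-en-4-yn-1-yl]oxy}diphenylsilane
Product: 8 tert-butyl{[(2E)-3-methylpenta-2,4-dien-1-yl]oxy}diphenylsilane
Conditions: H2 (1 atm), Pd/CaCO3 poisoned with Pb(OAc)2 (Lindlar catalyst), quinoline, hexane/EtOAc, rt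
Reagents that add atoms: none
Why: Lindlar semihydrogenation stops at the alkene stage for a terminal alkyne and should turn the enyne into the 1,3-diene without touching the configuration of the trisubstituted (E)-alkene.

Step 5
Reactants: 5 ethyl (2E)-6-[(tert-butyldimethylsilyl)oxy]-2-iodo-3-methylhex-2-enoate; 8 tert-butyl{[(2E)-3-methylpenta-2,4-dien-1-yl]oxy}diphenylsilane
Product: 10 ethyl (2Z)-6-[(tert-butyldimethylsilyl)oxy]-2-[(3E)-5-{[tert-butyl(diphenyl)silyl]oxy}-3-methylpent-3-en-1-yl]-3-methylhex-2-enoate, via alkylborane 9 (not isolated)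
Conditions: 8, 9-BBN-H, THF, 0 °C to rt; then 5, PdCl2(dppf), AsPh3, Cs2CO3, DMF/THF/H2O, rt
Reagents that add atoms: none
Why: 9-BBN-H hydroborates only the monosubstituted terminal alkene of the diene with boron at the terminal carbon (future C11), and the B-alkyl Suzuki–Miyaura coupling of this borane with the electron-poor alkenyl iodide proceeds with retention of the alkene geometry, so the C11–C16 chain is attached at C9 cis to the C8 methyl group.

Step 6
Reactants: 10 ethyl (2Z)-6-[(tert-butyldimethylsilyl)oxy]-2-[(3E)-5-{[tert-butyl(diphenyl)silyl]oxy}-3-methylpent-3-en-1-yl]-3-methylhex-2-enoate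
Product: 11 (2Z)-6-[(tert-butyldimethylsilyl)oxy]-2-[(3E)-5-{[tert-butyl(diphenyl)silyl]oxy}-3-methylpent-3-en-1-yl]-3-methylhex-2-en-1-ol
Conditions: i-Bu2AlH, CH2Cl2, −78 °C; aqueous potassium sodium tartrate
Reagents that add atoms: none
Why: i-Bu2AlH reduces the conjugated ester in a 1,2-fashion to the allylic alcohol (ester reduction) without affecting silyl ethers or alkenes.

Step 7
Reactants: 11 (2Z)-6-[(tert-butyldimethylsilyl)oxy]-2-[(3E)-5-{[tert-butyl(diphenyl)silyl]oxy}-3-methylpent-3-en-1-yl]-3-methylhex-2-en-1-ol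
Product: 13 (4Z,8E)-1-[(tert-butyldimethylsilyl)oxy]-10-{[tert-butyl(diphenyl)silyl]oxy}-5-ethynyl-4,8-dimethyldeca-4,8-diene, via enal 12 (not isolated)
Conditions: MnO2, THF, rt; then K2CO3, MeOH, dimethyl (1-diazo-2-oxopropyl)phosphonate, 0 °C to rt
Reagents that add atoms: dimethyl (1-diazo-2-oxopropyl)phosphonate, CC(=O)C(=[N+]=[N-])P(=O)(OC)OC
Why: MnO2 oxidises only the allylic alcohol, and the Seyferth–Gilbert homologation of the resulting aldehyde with the Ohira–Bestmann reagent in the same flask should convert the formyl carbon (C10) into the terminal alkyne C10≡C1, conjugate addition of methoxide being blocked by the fully substituted β-carbon.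

Step 8
Reactants: 13 (4Z,8E)-1-[(tert-butyldimethylsilyl)oxy]-10-{[tert-butyl(diphenyl)silyl]oxy}-5-ethynyl-4,8-dimethyldeca-4,8-diene
Product: 15 (4Z,6E)-1-[(tert-butyldimethylsilyl)oxy]-5-[(3E)-5-{[tert-butyl(diphenyl)silyl]oxy}-3-methylpent-3-en-1-yl]-4,6-dimethylnona-4,6,8-triene, via alkenylalane 14 (not isolated)
Conditions: AlMe3, Cp2ZrCl2, CH2Cl2, 0 °C to rt; then CH2=CHBr, Pd(PPh3)4, ZnCl2, THF, rt
Reagents that add atoms: trimethylaluminium, C[Al](C)C; vinyl bromide, C=CBr
Why: Zirconium-catalysed syn-methylalumination of the terminal alkyne (Negishi carboalumination) delivers methyl (C20) to C10 and aluminium to C1 on the same side, and the palladium-catalysed cross-coupling of the alkenylalane with vinyl bromide retains this geometry, which should give the (E)-configured C10=C1 bond (C9 trans to C2) of the terminal diene.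

Step 9
Reactants: 15 (4Z,6E)-1-[(tert-butyldimethylsilyl)oxy]-5-[(3E)-5-{[tert-butyl(diphenyl)silyl]oxy}-3-methylpent-3-en-1-yl]-4,6-dimethylnona-4,6,8-triene
Product: 16 (4Z,6E)-5-[(3E)-5-{[tert-butyl(diphenyl)silyl]oxy}-3-methylpent-3-en-1-yl]-4,6-dimethylnona-4,6,8-trien-1-ol
Conditions: pyridinium p-toluenesulfonate, MeOH, rt
Reagents that add atoms: none
Why: Acid-catalysed methanolysis cleaves the unhindered primary tert-butyldimethylsilyl ether much faster than the tert-butyldiphenylsilyl ether (selective desilylation), so only the C5 hydroxyl group should be released.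

Step 10
Reactants: 16 (4Z,6E)-5-[(3E)-5-{[tert-butyl(diphenyl)silyl]oxy}-3-methylpent-3-en-1-yl]-4,6-dimethylnona-4,6,8-trien-1-ol
Product: 17 (4Z,6E)-5-[(3E)-5-{[tert-butyl(diphenyl)silyl]oxy}-3-methylpent-3-en-1-yl]-4,6-dimethylnona-4,6,8-trienal
Conditions: Dess–Martin periodinane, NaHCO3, CH2Cl2, 0 °C to rt
Reagents that add atoms: none
Why: Dess–Martin oxidation under bicarbonate buffering converts the primary alcohol into the aldehyde without isomerising the triene or touching the silyl ether.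

Step 11
Reactants: 18 (4R)-4-benzyl-1,3-oxazolidin-2-one; 19 (diethoxyphosphoryl)acetic acid
Product: 21 (4R)-4-benzyl-3-[(diethoxyphosphoryl)acetyl]-1,3-oxazolidin-2-one, via mixed anhydride 20 (not isolated)
Conditions: 19, t-BuCOCl, Et3N, THF, −20 °C; then 18, LiCl, rt
Reagents that add atoms: none
Why: The acid is activated as its mixed pivalic anhydride and acylates the oxazolidinone nitrogen under LiCl/Et3N promotion (N-acylation), the unhindered phosphonoacetyl carbonyl group being attacked selectively and the stereocenter of the auxiliary staying untouched.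

Step 12
Reactants: 17 (4Z,6E)-5-[(3E)-5-{[tert-butyl(diphenyl)silyl]oxy}-3-methylpent-3-en-1-yl]-4,6-dimethylnona-4,6,8-trienal; 21 (4R)-4-benzyl-3-[(diethoxyphosphoryl)acetyl]-1,3-oxazolidin-2-one
Product: 22 (4R)-4-benzyl-3-{(2E,6Z,8E)-7-[(3E)-5-{[tert-butyl(diphenyl)silyl]oxy}-3-methylpent-3-en-1-yl]-6,8-dimethylundeca-2,6,8,10-tetraenoyl}-1,3-oxazolidin-2-one
Conditions: LiCl, i-Pr2NEt, MeCN, rt
Reagents that add atoms: none
Why: Horner–Wadsworth–Emmons olefination under mild LiCl/amine conditions should give the (E)-configured C4=C5 enoyl imide, the E geometry following from the thermodynamically controlled elimination of the stabilised phosphonate adduct.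

Step 13
Reactants: 22 (4R)-4-benzyl-3-{(2E,6Z,8E)-7-[(3E)-5-{[tert-butyl(diphenyl)silyl]oxy}-3-methylpent-3-en-1-yl]-6,8-dimethylundeca-2,6,8,10-tetraenoyl}-1,3-oxazolidin-2-one
Product: 23 (4R)-4-benzyl-3-({(1R,4aS,8aS)-5-[(3E)-5-{[tert-butyl(diphenyl)silyl]oxy}-3-methylpent-3-en-1-yl]-4a,6-dimethyl-1,2,4a,7,8,8a-hexahydronaphthalen-1-yl}carbonyl)-1,3-oxazolidin-2-one
Conditions: Me2AlCl (1.4 equiv), CH2Cl2, −30 °C to 0 °C; cold 1 M aqueous HCl
Reagents that add atoms: none
Why: Me2AlCl chelates the two imide carbonyl groups and the resulting cationic, s-cis-locked enoyl unit (C4=C5) adds across the diene C10=C1–C2=C3 in a concerted, asynchronous [4+2] cycloaddition that forms C5–C10 and C3–C4; the closest known reaction type is the Me2AlCl-promoted intramolecular Diels–Alder reaction of (E)-2,7,9-decatrienoyl oxazolidinones. Ring B closes as a six-membered ring in the fused (type 1) mode through the four-atom tether C6–C7–C8=C9, whose Z-tetrasubstituted alkene holds C7 and C10 cis and stands perpendicular to the diene in the transition state, and ring A is the cyclohexene created by the cycloaddition itself. The relative configuration of C5 and C10 follows from the endo transition state (imide carbonyl under the diene, tether exo), which for the (E)-dienophile and the (E)-configured diene terminus gives the trans ring fusion with H-5 anti to the C10 methyl group and places the acyl group at C4 cis to H-5. The absolute configuration is controlled by the (R)-benzyl group of the auxiliary, which shields one face of the chelated enoyl unit so that the diene adds to the opposite face of C4=C5, giving (5S,10S) in labdane numbering. The step needs endo and π-facial selectivity and sufficient reactivity at the fully substituted diene terminus C10: the chelated cationic dienophile, the short rigid tether and the small exo substituents (H at C4, C6 at C5) facing the inside methyl group secure these, and the regiochemistry is fixed by the tether because no other ring size is accessible. C4 is re-set in step 16, so only C5 and C10 have to be carried forward from this step.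

Step 14
Reactants: 23 (4R)-4-benzyl-3-({(1R,4aS,8aS)-5-[(3E)-5-{[tert-butyl(diphenyl)silyl]oxy}-3-methylpent-3-en-1-yl]-4a,6-dimethyl-1,2,4a,7,8,8a-hexahydronaphthalen-1-yl}carbonyl)-1,3-oxazolidin-2-one
Product: 24 2-(trimethylsilyl)ethyl (1R,4aS,8aS)-5-[(3E)-5-{[tert-butyl(diphenyl)silyl]oxy}-3-methylpent-3-en-1-yl]-4a,6-dimethyl-1,2,4a,7,8,8a-hexahydronaphthalene-1-carboxylate
Conditions: Me3SiCH2CH2OLi (from Me3SiCH2CH2OH and n-BuLi), THF, 0 °C; water
Reagents that add atoms: 2-(trimethylsilyl)ethanol, C[Si](C)(C)CCO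
Why: Lithium 2-(trimethylsilyl)ethoxide attacks the exocyclic imide carbonyl group (transesterification of an N-acyl oxazolidinone), which releases the auxiliary for recovery and gives an ester that fluoride can cleave later; epimerisation at C4 would be of no consequence because C4 is re-set in step 16.

Step 15
Reactants: 24 2-(trimethylsilyl)ethyl (1R,4aS,8aS)-5-[(3E)-5-{[tert-butyl(diphenyl)silyl]oxy}-3-methylpent-3-en-1-yl]-4a,6-dimethyl-1,2,4a,7,8,8a-hexahydronaphthalene-1-carboxylate
Product: 25 2-(trimethylsilyl)ethyl (1R,4aS,8aS)-5-[(3E)-5-{[tert-butyl(diphenyl)silyl]oxy}-3-methylpent-3-en-1-yl]-4a,6-dimethyl-1,2,3,4,4a,7,8,8a-octahydronaphthalene-1-carboxylate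
Conditions: 2-nitrobenzenesulfonylhydrazide, Et3N, CH2Cl2, rt
Reagents that add atoms: none
Why: Diimide, generated in situ from the sulfonylhydrazide, transfers two hydrogen atoms in a concerted syn fashion and is strongly sensitive to alkene substitution (diimide reduction), so the cis-disubstituted C1=C2 bond should be saturated while the trisubstituted C13=C14 and tetrasubstituted C8=C9 bonds remain; no stereocenter is created.

Step 16
Reactants: 25 2-(trimethylsilyl)ethyl (1R,4aS,8aS)-5-[(3E)-5-{[tert-butyl(diphenyl)silyl]oxy}-3-methylpent-3-en-1-yl]-4a,6-dimethyl-1,2,3,4,4a,7,8,8a-octahydronaphthalene-1-carboxylate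
Product: 27 2-(trimethylsilyl)ethyl (1S,4aS,8aR)-5-[(3E)-5-{[tert-butyl(diphenyl)silyl]oxy}-3-methylpent-3-en-1-yl]-1,4a,6-trimethyl-1,2,3,4,4a,7,8,8a-octahydronaphthalene-1-carboxylate, via lithium enolate 26 (not isolated)
Conditions: LiN(i-Pr)2, THF, −78 °C to 0 °C; then MeI, DMPU, −78 °C to rt
Reagents that add atoms: iodomethane, CI
Why: The exocyclic ester enolate at C4 is methylated by MeI from the α face (equatorial attack), because the β face is shielded by the syn-axial C10 methyl group, so the new methyl group (C18) becomes equatorial and the ester axial and cis to the C10 methyl group, i.e. (4S); reaction type: substrate-controlled enolate alkylation.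

Step 17
Reactants: 27 2-(trimethylsilyl)ethyl (1S,4aS,8aR)-5-[(3E)-5-{[tert-butyl(diphenyl)silyl]oxy}-3-methylpent-3-en-1-yl]-1,4a,6-trimethyl-1,2,3,4,4a,7,8,8a-octahydronaphthalene-1-carboxylate
Product: 28 (1S,4aS,8aR)-5-[(3E)-5-hydroxy-3-methylpent-3-en-1-yl]-1,4a,6-trimethyl-1,2,3,4,4a,7,8,8a-octahydronaphthalene-1-carboxylic acid
Conditions: Bu4NF, THF, rt to 40 °C; aqueous NH4Cl
Reagents that add atoms: none
Why: Fluoride attacks silicon in both protecting groups (fluoride-induced desilylation and β-elimination): the silyl ether gives the primary alcohol and the 2-(trimethylsilyl)ethyl ester fragments into ethene and the carboxylate, so the hindered axial ester is cleaved without any attack at its carbonyl group.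

Step 18
Reactants: 28 (1S,4aS,8aR)-5-[(3E)-5-hydroxy-3-methylpent-3-en-1-yl]-1,4a,6-trimethyl-1,2,3,4,4a,7,8,8a-octahydronaphthalene-1-carboxylic acid
Product: 29 (1S,4aS,8aR)-5-[(3E)-5-(acetyloxy)-3-methylpent-3-en-1-yl]-1,4a,6-trimethyl-1,2,3,4,4a,7,8,8a-octahydronaphthalene-1-carboxylic acid
Conditions: Ac2O, pyridine, DMAP (cat.), CH2Cl2, 0 °C to rt; aqueous work-up
Reagents that add atoms: acetic anhydride, CC(=O)OC(C)=O
Why: DMAP-catalysed acylation with acetic anhydride esterifies the primary allylic alcohol, whereas the hindered tertiary carboxylic acid is returned unchanged after aqueous work-up (selective O-acetylation).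

**Compound list**

1 | tert-butyldimethyl(pent-4-yn-1-yloxy)silane | C#CCCCO[Si](C)(C)C(C)(C)C | starting material
2 | {5-[(tert-butyldimethylsilyl)oxy]pent-1-yn-1-yl}lithium | [Li]C#CCCCO[Si](C)(C)C(C)(C)C | intermediate
3 | ethyl 6-[(tert-butyldimethylsilyl)oxy]hex-2-ynoate | CCOC(=O)C#CCCCO[Si](C)(C)C(C)(C)C | intermediate
4 | lithium methyl{(1E)-5-[(tert-butyldimethylsilyl)oxy]-1-(ethoxycarbonyl)-2-methylpent-1-en-1-yl}cuprate (copper cis to the new methyl group) | [Li+].CCOC(=O)/C([Cu-]C)=C(C)\CCCO[Si](C)(C)C(C)(C)C | intermediate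
5 | ethyl (2E)-6-[(tert-butyldimethylsilyl)oxy]-2-iodo-3-methylhex-2-enoate (iodine cis to methyl) | CCOC(=O)/C(I)=C(C)\CCCO[Si](C)(C)C(C)(C)C | intermediate
6 | (2E)-3-methylpent-2-en-4-yn-1-ol | C#C/C(C)=C/CO | starting material
7 | tert-butyl{[(2E)-3-methylpent-2-en-4-yn-1-yl]oxy}diphenylsilane | C#C/C(C)=C/CO[Si](c1ccccc1)(c1ccccc1)C(C)(C)C | intermediate
8 | tert-butyl{[(2E)-3-methylpenta-2,4-dien-1-yl]oxy}diphenylsilane | C=C/C(C)=C/CO[Si](c1ccccc1)(c1ccccc1)C(C)(C)C | intermediate
9 | 9-[(3E)-5-{[tert-butyl(diphenyl)silyl]oxy}-3-methylpent-3-en-1-yl]-9-borabicyclo[3.3.1]nonane | CC(C)(C)[Si](c1ccccc1)(c1ccccc1)OC/C=C(C)/CCB1C2CCCC1CCC2 | intermediate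
10 | ethyl (2Z)-6-[(tert-butyldimethylsilyl)oxy]-2-[(3E)-5-{[tert-butyl(diphenyl)silyl]oxy}-3-methylpent-3-en-1-yl]-3-methylhex-2-enoate | CCOC(=O)/C(CC/C(C)=C/CO[Si](c1ccccc1)(c1ccccc1)C(C)(C)C)=C(C)\CCCO[Si](C)(C)C(C)(C)C | intermediate
11 | (2Z)-6-[(tert-butyldimethylsilyl)oxy]-2-[(3E)-5-{[tert-butyl(diphenyl)silyl]oxy}-3-methylpent-3-en-1-yl]-3-methylhex-2-en-1-ol | OC/C(CC/C(C)=C/CO[Si](c1ccccc1)(c1ccccc1)C(C)(C)C)=C(C)\CCCO[Si](C)(C)C(C)(C)C | intermediate
12 | (2Z)-6-[(tert-butyldimethylsilyl)oxy]-2-[(3E)-5-{[tert-butyl(diphenyl)silyl]oxy}-3-methylpent-3-en-1-yl]-3-methylhex-2-enal | O=C/C(CC/C(C)=C/CO[Si](c1ccccc1)(c1ccccc1)C(C)(C)C)=C(C)\CCCO[Si](C)(C)C(C)(C)C | intermediate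
13 | (4Z,8E)-1-[(tert-butyldimethylsilyl)oxy]-10-{[tert-butyl(diphenyl)silyl]oxy}-5-ethynyl-4,8-dimethyldeca-4,8-diene | C#C/C(CC/C(C)=C/CO[Si](c1ccccc1)(c1ccccc1)C(C)(C)C)=C(C)\CCCO[Si](C)(C)C(C)(C)C | intermediate
14 | dimethyl{(1E,3Z)-7-[(tert-butyldimethylsilyl)oxy]-3-[(3E)-5-{[tert-butyl(diphenyl)silyl]oxy}-3-methylpent-3-en-1-yl]-2,4-dimethylhepta-1,3-dien-1-yl}alane | C[Al](C)/C=C(\C)/C(CC/C(C)=C/CO[Si](c1ccccc1)(c1ccccc1)C(C)(C)C)=C(C)\CCCO[Si](C)(C)C(C)(C)C | intermediate
15 | (4Z,6E)-1-[(tert-butyldimethylsilyl)oxy]-5-[(3E)-5-{[tert-butyl(diphenyl)silyl]oxy}-3-methylpent-3-en-1-yl]-4,6-dimethylnona-4,6,8-triene | C=C/C=C(\C)/C(CC/C(C)=C/CO[Si](c1ccccc1)(c1ccccc1)C(C)(C)C)=C(C)\CCCO[Si](C)(C)C(C)(C)C | intermediate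
16 | (4Z,6E)-5-[(3E)-5-{[tert-butyl(diphenyl)silyl]oxy}-3-methylpent-3-en-1-yl]-4,6-dimethylnona-4,6,8-trien-1-ol | C=C/C=C(\C)/C(CC/C(C)=C/CO[Si](c1ccccc1)(c1ccccc1)C(C)(C)C)=C(C)\CCCO | intermediate
17 | (4Z,6E)-5-[(3E)-5-{[tert-butyl(diphenyl)silyl]oxy}-3-methylpent-3-en-1-yl]-4,6-dimethylnona-4,6,8-trienal | C=C/C=C(\C)/C(CC/C(C)=C/CO[Si](c1ccccc1)(c1ccccc1)C(C)(C)C)=C(C)\CCC=O | intermediate
18 | (4R)-4-benzyl-1,3-oxazolidin-2-one | O=C1N[C@H](Cc2ccccc2)CO1 | starting material
19 | (diethoxyphosphoryl)acetic acid | CCOP(=O)(OCC)CC(=O)O | starting material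
20 | (diethoxyphosphoryl)acetic pivalic anhydride | CCOP(=O)(OCC)CC(=O)OC(=O)C(C)(C)C | intermediate
21 | (4R)-4-benzyl-3-[(diethoxyphosphoryl)acetyl]-1,3-oxazolidin-2-one | CCOP(=O)(OCC)CC(=O)N1C(=O)OC[C@H]1Cc1ccccc1 | intermediate
22 | (4R)-4-benzyl-3-{(2E,6Z,8E)-7-[(3E)-5-{[tert-butyl(diphenyl)silyl]oxy}-3-methylpent-3-en-1-yl]-6,8-dimethylundeca-2,6,8,10-tetraenoyl}-1,3-oxazolidin-2-one | C=C/C=C(\C)/C(CC/C(C)=C/CO[Si](c1ccccc1)(c1ccccc1)C(C)(C)C)=C(C)\CC/C=C/C(=O)N1C(=O)OC[C@H]1Cc1ccccc1 | intermediate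
23 | (4R)-4-benzyl-3-({(1R,4aS,8aS)-5-[(3E)-5-{[tert-butyl(diphenyl)silyl]oxy}-3-methylpent-3-en-1-yl]-4a,6-dimethyl-1,2,4a,7,8,8a-hexahydronaphthalen-1-yl}carbonyl)-1,3-oxazolidin-2-one | CC(C)(C)[Si](c1ccccc1)(c1ccccc1)OC/C=C(\C)CCC1=C(C)CC[C@H]2[C@H](C(=O)N3C(=O)OC[C@H]3Cc3ccccc3)CC=C[C@]12C | intermediate
24 | 2-(trimethylsilyl)ethyl (1R,4aS,8aS)-5-[(3E)-5-{[tert-butyl(diphenyl)silyl]oxy}-3-methylpent-3-en-1-yl]-4a,6-dimethyl-1,2,4a,7,8,8a-hexahydronaphthalene-1-carboxylate | CC(C)(C)[Si](c1ccccc1)(c1ccccc1)OC/C=C(\C)CCC1=C(C)CC[C@H]2[C@H](C(=O)OCC[Si](C)(C)C)CC=C[C@]12C | intermediate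
25 | 2-(trimethylsilyl)ethyl (1R,4aS,8aS)-5-[(3E)-5-{[tert-butyl(diphenyl)silyl]oxy}-3-methylpent-3-en-1-yl]-4a,6-dimethyl-1,2,3,4,4a,7,8,8a-octahydronaphthalene-1-carboxylate | CC(C)(C)[Si](c1ccccc1)(c1ccccc1)OC/C=C(\C)CCC1=C(C)CC[C@H]2[C@H](C(=O)OCC[Si](C)(C)C)CCC[C@]12C | intermediate
26 | lithium enolate of 25 (C4 trigonal; C5 and C10 as in 25) | CC(C)(C)[Si](c1ccccc1)(c1ccccc1)OC/C=C(\C)CCC1=C(C)CC[C@H]2C(=C(O[Li])OCC[Si](C)(C)C)CCC[C@]12C | intermediate
27 | 2-(trimethylsilyl)ethyl (1S,4aS,8aR)-5-[(3E)-5-{[tert-butyl(diphenyl)silyl]oxy}-3-methylpent-3-en-1-yl]-1,4a,6-trimethyl-1,2,3,4,4a,7,8,8a-octahydronaphthalene-1-carboxylate | CC(C)(C)[Si](c1ccccc1)(c1ccccc1)OC/C=C(\C)CCC1=C(C)CC[C@H]2[C@@](C)(C(=O)OCC[Si](C)(C)C)CCC[C@]12C | intermediate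
28 | (1S,4aS,8aR)-5-[(3E)-5-hydroxy-3-methylpent-3-en-1-yl]-1,4a,6-trimethyl-1,2,3,4,4a,7,8,8a-octahydronaphthalene-1-carboxylic acid | OC/C=C(\C)CCC1=C(C)CC[C@H]2[C@@](C)(C(=O)O)CCC[C@]12C | intermediate
29 | (1S,4aS,8aR)-5-[(3E)-5-(acetyloxy)-3-methylpent-3-en-1-yl]-1,4a,6-trimethyl-1,2,3,4,4a,7,8,8a-octahydronaphthalene-1-carboxylic acid (15-acetoxylabda-8,13E-dien-19-oic acid) | CC(=O)OC/C=C(\C)CCC1=C(C)CC[C@H]2[C@@](C)(C(=O)O)CCC[C@]12C | target

**Step count and risks**

Total step count: 18. Longest linear sequence: 15 steps (steps 1, 2, 5–10 and 12–18, from compound 1).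

The three steps most likely to fail:

Step 13 (key cycloaddition). The cycloaddition may be slow at the fully substituted diene terminus C10, the electron-rich triene may ionise or oligomerise under the Lewis acid, or endo and facial selectivity may erode. The fallback changes both the activation mode and the source of asymmetry, from auxiliary plus Lewis acid to iminium-ion organocatalysis. It sets out from aldehyde 17. Wittig olefination with (triphenylphosphoranylidene)acetaldehyde (toluene, 80 °C) should give the (2E)-configured tetraenal F1. Treatment with the triflic acid salt of (2R,5R)-5-benzyl-2-tert-butyl-3-methylimidazolidin-4-one (20 mol%, MeCN/H2O, 0 °C to rt) should bring about the endo-selective intramolecular Diels–Alder reaction of the (E)-iminium ion on the face opposite the benzyl group and give bicyclic aldehyde F2. Oxidation with NaClO2/NaH2PO4/2-methyl-2-butene should give carboxylic acid F3, and esterification with 2-(trimethylsilyl)ethanol (dicyclohexylcarbodiimide, DMAP, CH2Cl2) comes back to the route at ester 24.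

Step 16 (C4 methylation). Enolisation at the hindered axial C4–H may be incomplete, or the alkylation may show poor facial selectivity. The fallback moves the alkylation to the aldehyde oxidation level, where the α-hydrogen is far more acidic and the enolate forms reversibly under alkoxide conditions. It sets out from ester 25. LiAlH4 (THF, 0 °C) should give primary alcohol F4, and Dess–Martin oxidation should give aldehyde F5. KOt-Bu and MeI (THF/t-BuOH, 0 °C) should give the C-methylated aldehyde F6 by equatorial attack anti to the C10 methyl group. Oxidation with NaClO2/NaH2PO4/2-methyl-2-butene should give silyl-protected acid F7, and Bu4NF (THF) comes back to the route at hydroxy acid 28.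

Step 7 (one-pot oxidation and alkyne homologation). The tetrasubstituted enal may lose its alkene geometry through its dienolate in basic methanol, or the diazophosphonate anion may add too slowly to the hindered formyl group. The fallback replaces the basic diazo homologation by a non-basic dibromo-olefination followed by a carbenoid rearrangement at low temperature. It sets out from allylic alcohol 11, which is oxidised with MnO2 as before, and enal 12 is then isolated by filtration. CBr4 and PPh3 (CH2Cl2, 0 °C; Corey–Fuchs olefination) should give dibromoalkene F8. n-BuLi (2.2 equiv, THF, −78 °C; Fritsch–Buttenberg–Wiechell rearrangement), followed by aqueous NH4Cl, comes back to the route at enyne 13.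

Further compounds
F1 | step 13 | (2E,6Z,8E)-7-[(3E)-5-{[tert-butyl(diphenyl)silyl]oxy}-3-methylpent-3-en-1-yl]-6,8-dimethylundeca-2,6,8,10-tetraenal | C=C/C=C(\C)/C(CC/C(C)=C/CO[Si](c1ccccc1)(c1ccccc1)C(C)(C)C)=C(C)\CC/C=C/C=O
F2 | step 13 | (1R,4aS,8aS)-5-[(3E)-5-{[tert-butyl(diphenyl)silyl]oxy}-3-methylpent-3-en-1-yl]-4a,6-dimethyl-1,2,4a,7,8,8a-hexahydronaphthalene-1-carbaldehyde | CC(C)(C)[Si](c1ccccc1)(c1ccccc1)OC/C=C(\C)CCC1=C(C)CC[C@H]2[C@H](C=O)CC=C[C@]12C
F3 | step 13 | (1R,4aS,8aS)-5-[(3E)-5-{[tert-butyl(diphenyl)silyl]oxy}-3-methylpent-3-en-1-yl]-4a,6-dimethyl-1,2,4a,7,8,8a-hexahydronaphthalene-1-carboxylic acid | CC(C)(C)[Si](c1ccccc1)(c1ccccc1)OC/C=C(\C)CCC1=C(C)CC[C@H]2[C@H](C(=O)O)CC=C[C@]12C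
F4 | step 16 | {(1R,4aS,8aS)-5-[(3E)-5-{[tert-butyl(diphenyl)silyl]oxy}-3-methylpent-3-en-1-yl]-4a,6-dimethyl-1,2,3,4,4a,7,8,8a-octahydronaphthalen-1-yl}methanol | CC(C)(C)[Si](c1ccccc1)(c1ccccc1)OC/C=C(\C)CCC1=C(C)CC[C@H]2[C@H](CO)CCC[C@]12C
F5 | step 16 | (1R,4aS,8aS)-5-[(3E)-5-{[tert-butyl(diphenyl)silyl]oxy}-3-methylpent-3-en-1-yl]-4a,6-dimethyl-1,2,3,4,4a,7,8,8a-octahydronaphthalene-1-carbaldehyde | CC(C)(C)[Si](c1ccccc1)(c1ccccc1)OC/C=C(\C)CCC1=C(C)CC[C@H]2[C@H](C=O)CCC[C@]12C
F6 | step 16 | (1S,4aS,8aR)-5-[(3E)-5-{[tert-butyl(diphenyl)silyl]oxy}-3-methylpent-3-en-1-yl]-1,4a,6-trimethyl-1,2,3,4,4a,7,8,8a-octahydronaphthalene-1-carbaldehyde | CC(C)(C)[Si](c1ccccc1)(c1ccccc1)OC/C=C(\C)CCC1=C(C)CC[C@H]2[C@@](C)(C=O)CCC[C@]12C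
F7 | step 16 | (1S,4aS,8aR)-5-[(3E)-5-{[tert-butyl(diphenyl)silyl]oxy}-3-methylpent-3-en-1-yl]-1,4a,6-trimethyl-1,2,3,4,4a,7,8,8a-octahydronaphthalene-1-carboxylic acid | CC(C)(C)[Si](c1ccccc1)(c1ccccc1)OC/C=C(\C)CCC1=C(C)CC[C@H]2[C@@](C)(C(=O)O)CCC[C@]12C
F8 | step 7 | (4Z,8E)-1-[(tert-butyldimethylsilyl)oxy]-10-{[tert-butyl(diphenyl)silyl]oxy}-5-(2,2-dibromoethenyl)-4,8-dimethyldeca-4,8-diene | BrC(Br)=C/C(CC/C(C)=C/CO[Si](c1ccccc1)(c1ccccc1)C(C)(C)C)=C(C)\CCCO[Si](C)(C)C(C)(C)C
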